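Cuts, in retrosynthetic order: the acid is closed back onto the C7 oxygen as an enol lactone; then C6–prenyl (re-aromatisation); C6–CH2 to the cyclobutylmethyl arm; C2'–isopropenyl; cyclobutane bonds C3'–C4' and C1'–C2'. In the core the cuts are pyranone bonds C4–C4a and O1–C2 and the C–propyl bond of the side chain.
Enabling feature: in the four-membered ring the quaternary C3' (CMe2) lies between the ring CH2 (C4') and the methine C2', and C1' carries the one-carbon arm to C6. C2'–C3' is therefore the C=C of an isobutyraldehyde enamine, and C4'–C1' plus the arm carbon is an acrylate. Because C3' has no hydrogen, the Michael adduct can only close to the ring.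
Fragment A, forward: enamine + methyl acrylate → aminocyclobutane (first ring) → amine expelled → achiral cyclobutene ester → isopropenyl added → alcohol → iodide.
Fragment B, forward: 5,7-dimethoxycoumarin → propyl added at C4 → acylation at C8 → lactone opened and pyranone closed on the freed oxygen → demethylation with a new lactone on the other flank → C6 iodide.
Endgame: Negishi union at C6, dearomatising C6-prenylation, opening of the lactone.
Stereochemistry: C2' comes from a rhodium/chiral diene catalyst, C1' from equilibration to the trans ester, the side-chain carbon from a copper/ferrocenyl diphosphine catalyst, and C6 from a palladium/chiral diphosphine catalyst.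

Key step: step 2

Numbering: C1'–C4' is the cyclobutane (C1' bears the CH2 arm, C2' the isopropenyl group, C3' = CMe2, C4' = CH2). C6 is the same carbon in the chromanone numbering of the target and in the pyrano[2,3-f]chromene numbering of the tricyclic lactones. Steps 8 and 9 use coumarin numbering.
Assumption: the absolute sense of induction of the chiral ligands in steps 8 and 15 is assigned by analogy with their known substrate classes. These two ligands are sold in both mirror-image forms, so the antipode is taken if a first run shows the opposite sense. The diene of step 5 is also sold in both forms, and a first run settles the choice.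

Step 1
Reactants: 1 isobutyraldehyde; 2 dimethylamine
Product: 4 N,N,2-trimethylprop-1-en-1-amine, via aminal 3 (not isolated)
Conditions: Me2NH (2.2 equiv), K2CO3, neat, 0 → 25 °C; then distillation (the aminal cracks in the still)
Reagents that add atoms: none
Why: A secondary amine condenses with an α-branched aldehyde over a desiccant to the aminal, which loses one amine on heating (classical enamine synthesis), and no stereocentre is formed.

Step 2
Reactants: 4 N,N,2-trimethylprop-1-en-1-amine; 5 methyl acrylate
Product: 7 methyl 2-(dimethylamino)-3,3-dimethylcyclobutane-1-carboxylate (racemic cis/trans mixture), via iminium–enolate zwitterion 6 (not isolated)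
Conditions: neat, hydroquinone (0.5 mol %), sealed steel vessel, 170 °C
Reagents that add atoms: none
Why: The electron-rich β-carbon of 4 adds to the CH2 terminus of 5 (Michael addition, forming C3'–C4') to give zwitterion 6, whose ester enolate carbon then attacks the iminium carbon (Mannich closure, forming C1'–C2'). The closest known reaction type is the thermal, stepwise [2+2] cycloaddition of β,β-disubstituted aldehyde enamines with acrylates, acrylonitrile or fumarates, to which this pair of partners belongs. The four-membered ring closes in a 4-exo-trig (enolexo) mode onto the C=N+ bond. The two new stereocentres C1' and C2' are not controlled and need not be, because both become sp2 carbons in step 4. Only orientation and chemoselectivity are required: the polarity match (enamine β-carbon to acrylate β-carbon) fixes the head-to-tail regiochemistry. The two methyl groups on the enamine β-carbon leave 6 no proton to shift, so an open-chain Michael product cannot form and ring closure or harmless reversion are the only outlets.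

Step 3
Reactants: 7 methyl 2-(dimethylamino)-3,3-dimethylcyclobutane-1-carboxylate
Product: 8 2-(methoxycarbonyl)-N,N,N,4,4-pentamethylcyclobutan-1-aminium iodide
Conditions: MeI (1.5 equiv), acetone, 25 → 40 °C
Reagents that add atoms: iodomethane, CI
Why: SN2 N-methylation (Menshutkin reaction) turns the tertiary amine into a leaving group while the ester is inert to MeI.

Step 4
Reactants: 8 2-(methoxycarbonyl)-N,N,N,4,4-pentamethylcyclobutan-1-aminium iodide
Product: 9 methyl 3,3-dimethylcyclobut-1-ene-1-carboxylate
Conditions: KOt-Bu (1.05 equiv), THF, 0 → 25 °C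
Reagents that add atoms: none
Why: In this Hofmann elimination of E1cB type only C1' offers a β-hydrogen (C3' is quaternary) and that hydrogen is acidified by the ester, so both diastereomers converge on one achiral conjugated cyclobutene.

Step 5
Reactants: 9 methyl 3,3-dimethylcyclobut-1-ene-1-carboxylate; 10 isopropenylboronic acid pinacol ester
Product: 12 methyl (1R,2R)-3,3-dimethyl-2-(prop-1-en-2-yl)cyclobutane-1-carboxylate (trans), via cis ester 11 (not isolated)
Conditions: 10 (3 equiv), [RhCl(C2H4)2]2 (2.5 mol %), 2,5-diphenylbicyclo[2.2.2]octa-2,5-diene (5.5 mol %, in the mirror-image form that leads to 12), KOH (0.3 equiv), 1,4-dioxane/H2O 10:1, 50 °C; crude product then NaOMe (0.2 equiv), MeOH, 25 °C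
Reagents that add atoms: none
Why: Proposed new method: the isopropenyl group should pass from boron to a hydroxorhodium–diene complex, add syn across the strained C1'=C2' bond (carbon to the β-carbon C2', rhodium to C1' as an oxa-π-allyl) and be released by protonolysis, the relief of cyclobutene strain offsetting the neopentyl crowding at C2'; the C2-symmetric diene shields one face of the flat, achiral ring and so sets C2' as R, C1' is then fixed by methoxide equilibration of 11 to the more stable trans ester, and an ethylene-ligated rhodium source is chosen so that no achiral diene complex gives a racemic background; the closest known reactions are the rhodium/chiral diene 1,4-addition of arylboronic acids to cyclobut-1-enecarboxylates and of alkenylboron reagents to enones and enoates (Hayashi–Miyaura reaction).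

Step 6
Reactants: 12 methyl (1R,2R)-3,3-dimethyl-2-(prop-1-en-2-yl)cyclobutane-1-carboxylate
Product: 13 [(1R,2R)-3,3-dimethyl-2-(prop-1-en-2-yl)cyclobutyl]methanol
Conditions: LiAlH4, Et2O, 0 °C; Na2SO4·10H2O quench
Reagents that add atoms: none
Why: Hydride reduction of the ester to the primary alcohol leaves the isolated alkene and both stereocentres untouched.

Step 7
Reactants: 13 [(1R,2R)-3,3-dimethyl-2-(prop-1-en-2-yl)cyclobutyl]methanol
Product: 14 (1R,2R)-1-(iodomethyl)-3,3-dimethyl-2-(prop-1-en-2-yl)cyclobutane
Conditions: I2, PPh3, imidazole, CH2Cl2, 0 → 25 °C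
Reagents that add atoms: iodine, II
Why: The Appel-type iodination displaces the oxyphosphonium group by SN2 at the primary carbon, so no cyclobutylcarbinyl cation (ring expansion) arises and C1' is not touched.

Step 8
Reactants: 15 5,7-dimethoxycoumarin; 16 n-propylmagnesium bromide
Product: 17 (4R)-5,7-dimethoxy-4-propylchroman-2-one
Conditions: CuBr·SMe2 (5 mol %), (R)-1-[(S)-2-(dicyclohexylphosphino)ferrocenyl]ethyldiphenylphosphine (6 mol %), 16 (1.3 equiv), t-BuOMe/CH2Cl2, −72 °C; 1 M HCl quench at −72 °C
Reagents that add atoms: none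
Why: Copper-catalysed asymmetric conjugate addition of alkyl Grignard reagents to coumarins with ferrocenyl diphosphines is an established reaction in which the ligand-bound alkylcopper species selects one face of the planar lactone and so sets the propyl-bearing carbon as R, the low temperature suppressing 1,2-addition.

Step 9
Reactants: 17 (4R)-5,7-dimethoxy-4-propylchroman-2-one; 18 3-methylbut-2-enoic acid
Product: 20 (4R)-5,7-dimethoxy-8-(3-methylbut-2-enoyl)-4-propylchroman-2-one, via mixed anhydride 19 (not isolated)
Conditions: 18 (1.3 equiv), (CF3CO)2O (1.5 equiv), CH2Cl2, 0 → 25 °C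
Reagents that add atoms: none
Why: Friedel–Crafts acylation by the acyl trifluoroacetate should go to C8, which is ortho to 7-OMe, para to 5-OMe and flanked by the tied-back ring oxygen, rather than to C6 wedged between two methoxy groups (the site preference known for related 5,7-dioxygenated coumarins), and the metal-free medium avoids loss of the 7-O-methyl group.

Step 10
Reactants: 20 (4R)-5,7-dimethoxy-8-(3-methylbut-2-enoyl)-4-propylchroman-2-one
Product: 22 methyl (3R)-3-(5,7-dimethoxy-2,2-dimethyl-4-oxochroman-8-yl)hexanoate, via phenol enone 21 (not isolated)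
Conditions: NaOMe (0.3 equiv), MeOH, 0 → 25 °C
Reagents that add atoms: methanol, CO
Why: Methoxide opens the aryl lactone by transesterification and the liberated phenoxide, the only free oxygen next to the enone, closes the 2,2-dimethylpyranone by 6-endo-trig oxa-Michael addition, so the ring oxygen is necessarily the one adjacent to the side chain.

Step 11
Reactants: 22 methyl (3R)-3-(5,7-dimethoxy-2,2-dimethyl-4-oxochroman-8-yl)hexanoate
Product: 24 (10R)-5-hydroxy-2,2-dimethyl-10-propyl-2,3,9,10-tetrahydro-4H,8H-pyrano[2,3-f]chromene-4,8-dione, via dihydroxy ester 23 (not isolated)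
Conditions: BBr3 (5 equiv), CH2Cl2, −78 → 20 °C; H2O quench; crude product with pyridinium p-toluenesulfonate (5 mol %), toluene, 40 °C
Reagents that add atoms: none
Why: BBr3 cleaves both aryl methyl ethers while the pyranone oxygen, a weakly basic vinylogous-ester oxygen, should survive at or below room temperature, and the freed 7-OH, the only hydroxyl next to the side chain, lactonises onto the ester to leave just the chelated 5-OH free.

Step 12
Reactants: 24 (10R)-5-hydroxy-2,2-dimethyl-10-propyl-2,3,9,10-tetrahydro-4H,8H-pyrano[2,3-f]chromene-4,8-dione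
Product: 25 (10R)-5-hydroxy-6-iodo-2,2-dimethyl-10-propyl-2,3,9,10-tetrahydro-4H,8H-pyrano[2,3-f]chromene-4,8-dione
Conditions: N-iodosuccinimide (1.05 equiv), MeCN, 0 °C, dark
Reagents that add atoms: N-iodosuccinimide, O=C1CCC(=O)N1I
Why: Electrophilic aromatic iodination can strike only the single remaining aromatic C–H, C6, which is ortho to the free phenol.

Step 13
Reactants: 14 (1R,2R)-1-(iodomethyl)-3,3-dimethyl-2-(prop-1-en-2-yl)cyclobutane; 25 (10R)-5-hydroxy-6-iodo-2,2-dimethyl-10-propyl-2,3,9,10-tetrahydro-4H,8H-pyrano[2,3-f]chromene-4,8-dione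
Product: 29 (10R)-6-{[(1S,2R)-3,3-dimethyl-2-(prop-1-en-2-yl)cyclobutyl]methyl}-5-hydroxy-2,2-dimethyl-10-propyl-2,3,9,10-tetrahydro-4H,8H-pyrano[2,3-f]chromene-4,8-dione, via alkyllithium 26 (not isolated), via alkylzinc bromide 27 (not isolated), via lithium phenoxide 28 (not isolated)
Conditions: flask A: 14, t-BuLi (2.05 equiv), Et2O/pentane, −78 °C, then ZnBr2 (1.1 equiv) in THF, −78 → 0 °C; flask B: 25, LiN(SiMe3)2 (1.0 equiv), THF, −20 °C; combine, Pd(OAc)2 (5 mol %), SPhos (10 mol %), THF, 25 → 40 °C; 1 M HCl work-up
Reagents that add atoms: none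
Why: In this Negishi sp3–sp2 coupling the cold iodine–lithium exchange (polar for primary iodides) and immediate transmetalation to zinc should keep the cyclobutylmethyl unit intact, palladium/SPhos is known to join primary alkylzinc halides to doubly ortho-substituted aryl iodides in the presence of esters and ketones, and prior deprotonation of the phenol prevents protonolysis of the zinc reagent.

Step 14
Reactants: 30 3-methylbut-2-en-1-ol; 31 di-tert-butyl dicarbonate
Product: 32 tert-butyl 3-methylbut-2-en-1-yl carbonate
Conditions: 31 (1.1 equiv), n-Bu4NHSO4 (5 mol %), 30% aq NaOH, CH2Cl2, 0 → 25 °C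
Reagents that add atoms: none
Why: Phase-transfer O-acylation of a primary allylic alcohol with the dicarbonate is the usual access to allylic tert-butyl carbonates.

Step 15
Reactants: 29 (10R)-6-{[(1S,2R)-3,3-dimethyl-2-(prop-1-en-2-yl)cyclobutyl]methyl}-5-hydroxy-2,2-dimethyl-10-propyl-2,3,9,10-tetrahydro-4H,8H-pyrano[2,3-f]chromene-4,8-dione; 32 tert-butyl 3-methylbut-2-en-1-yl carbonate
Product: 33 (6S,10R)-6-{[(1S,2R)-3,3-dimethyl-2-(prop-1-en-2-yl)cyclobutyl]methyl}-2,2-dimethyl-6-(3-methylbut-2-en-1-yl)-10-propyl-2,3,9,10-tetrahydro-4H,8H-pyrano[2,3-f]chromene-4,5,8(6H)-trione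
Conditions: Pd2(dba)3·CHCl3 (2.5 mol %), (1R,2R)-N,N'-bis[2-(diphenylphosphino)benzoyl]cyclohexane-1,2-diamine (7.5 mol %), 32 (1.5 equiv), toluene, 25 °C
Reagents that add atoms: none
Why: Proposed new method: zerovalent palladium should ionise 32 to a 1,1-dimethylallyl–palladium cation, CO2 and tert-butoxide, which deprotonates the chelated 5-OH; O-prenylation of so acidic a phenol is reversible under the catalyst, whereas attack of C6 (ortho to the phenoxide oxygen, para to the ring ether oxygen, and the only ring carbon that neither bears the acyl group nor is buried under the branched side chain) on the unsubstituted allyl terminus forms the C–C bond and a push–pull dienone; the chiral pocket of the C2-symmetric diphosphine tells apart the two faces of the flat phenoxide, whose flanks (phenoxide oxygen against lactone oxygen) differ strongly, and so sets C6 under catalyst control with the other stereocentres too remote to interfere, and the neutral medium spares the lactone; the closest known reactions are the palladium-catalysed intermolecular asymmetric allylic dearomatisation of 1,3-disubstituted 2-naphthols, the racemic palladium-catalysed dearomative allylation of phloroglucinol ethers and the ligand-controlled linear asymmetric prenylation of oxindoles (Tsuji–Trost allylation).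

Step 16
Reactants: 33 (6S,10R)-6-{[(1S,2R)-3,3-dimethyl-2-(prop-1-en-2-yl)cyclobutyl]methyl}-2,2-dimethyl-6-(3-methylbut-2-en-1-yl)-10-propyl-2,3,9,10-tetrahydro-4H,8H-pyrano[2,3-f]chromene-4,5,8(6H)-trione
Product: 34 (3R)-3-[(6R)-6-{[(1S,2R)-3,3-dimethyl-2-(prop-1-en-2-yl)cyclobutyl]methyl}-5-hydroxy-2,2-dimethyl-6-(3-methylbut-2-en-1-yl)-4,7-dioxo-3,4,6,7-tetrahydro-2H-chromen-8-yl]hexanoic acid
Conditions: LiOH (2.5 equiv), THF/H2O, 0 °C; then 1 M HCl to pH 3
Reagents that add atoms: lithium hydroxide, [Li+].[OH-]
Why: The enol lactone is a vinylogous anhydride and by far the most electrophilic carbonyl, so cold saponification opens it to carboxylate and stabilised enolate, which on acidification give the acid and the chelated enol tautomer (the change of the C6 descriptor from S to R only reflects changed priorities), and no stereocentre is enolisable.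

Compound list
1 | isobutyraldehyde | CC(C)C=O | starting material
2 | dimethylamine | CNC | starting material
3 | N,N,N',N',2-pentamethylpropane-1,1-diamine (aminal) | CC(C)C(N(C)C)N(C)C | intermediate
4 | N,N,2-trimethylprop-1-en-1-amine | CC(C)=CN(C)C | intermediate
5 | methyl acrylate | C=CC(=O)OC | starting material
6 | iminium–enolate zwitterion | COC([O-])=CCC(C)(C)C=[N+](C)C | intermediate
7 | methyl 2-(dimethylamino)-3,3-dimethylcyclobutane-1-carboxylate, racemic, both diastereomers | COC(=O)C1CC(C)(C)C1N(C)C | intermediate
8 | 2-(methoxycarbonyl)-N,N,N,4,4-pentamethylcyclobutan-1-aminium iodide | COC(=O)C1CC(C)(C)C1[N+](C)(C)C.[I-] | intermediate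
9 | methyl 3,3-dimethylcyclobut-1-ene-1-carboxylate | COC(=O)C1=CC(C)(C)C1 | intermediate
10 | isopropenylboronic acid pinacol ester | C=C(C)B1OC(C)(C)C(C)(C)O1 | starting material
11 | methyl (1S,2R)-3,3-dimethyl-2-(prop-1-en-2-yl)cyclobutane-1-carboxylate (cis) | C=C(C)[C@H]1[C@@H](C(=O)OC)CC1(C)C | intermediate
12 | methyl (1R,2R)-3,3-dimethyl-2-(prop-1-en-2-yl)cyclobutane-1-carboxylate (trans) | C=C(C)[C@H]1[C@H](C(=O)OC)CC1(C)C | intermediate
13 | [(1R,2R)-3,3-dimethyl-2-(prop-1-en-2-yl)cyclobutyl]methanol | C=C(C)[C@H]1[C@H](CO)CC1(C)C | intermediate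
14 | (1R,2R)-1-(iodomethyl)-3,3-dimethyl-2-(prop-1-en-2-yl)cyclobutane | C=C(C)[C@H]1[C@H](CI)CC1(C)C | intermediate
15 | 5,7-dimethoxycoumarin | COc1cc(OC)c2ccc(=O)oc2c1 | starting material
16 | n-propylmagnesium bromide | CCC[Mg]Br | starting material
17 | (4R)-5,7-dimethoxy-4-propylchroman-2-one | CCC[C@@H]1CC(=O)Oc2cc(OC)cc(OC)c21 | intermediate
18 | 3-methylbut-2-enoic acid | CC(C)=CC(=O)O | starting material
19 | 3-methylbut-2-enoic trifluoroacetic anhydride | CC(C)=CC(=O)OC(=O)C(F)(F)F | intermediate
20 | (4R)-5,7-dimethoxy-8-(3-methylbut-2-enoyl)-4-propylchroman-2-one | CCC[C@@H]1CC(=O)Oc2c(C(=O)C=C(C)C)c(OC)cc(OC)c21 | intermediate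
21 | methyl (3R)-3-[2-hydroxy-4,6-dimethoxy-3-(3-methylbut-2-enoyl)phenyl]hexanoate | CCC[C@H](CC(=O)OC)c1c(OC)cc(OC)c(C(=O)C=C(C)C)c1O | intermediate
22 | methyl (3R)-3-(5,7-dimethoxy-2,2-dimethyl-4-oxochroman-8-yl)hexanoate | CCC[C@H](CC(=O)OC)c1c(OC)cc(OC)c2c1OC(C)(C)CC2=O | intermediate
23 | methyl (3R)-3-(5,7-dihydroxy-2,2-dimethyl-4-oxochroman-8-yl)hexanoate | CCC[C@H](CC(=O)OC)c1c(O)cc(O)c2c1OC(C)(C)CC2=O | intermediate
24 | (10R)-5-hydroxy-2,2-dimethyl-10-propyl-2,3,9,10-tetrahydro-4H,8H-pyrano[2,3-f]chromene-4,8-dione | CCC[C@@H]1CC(=O)Oc2cc(O)c3c(OC(C)(C)CC3=O)c21 | intermediate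
25 | (10R)-5-hydroxy-6-iodo-2,2-dimethyl-10-propyl-2,3,9,10-tetrahydro-4H,8H-pyrano[2,3-f]chromene-4,8-dione | CCC[C@@H]1CC(=O)Oc2c(I)c(O)c3c(OC(C)(C)CC3=O)c21 | intermediate
26 | {[3,3-dimethyl-2-(prop-1-en-2-yl)cyclobutyl]methyl}lithium, configuration as in 14 | C=C(C)[C@H]1[C@H](C[Li])CC1(C)C | intermediate
27 | {[3,3-dimethyl-2-(prop-1-en-2-yl)cyclobutyl]methyl}zinc bromide, configuration as in 14 | C=C(C)[C@H]1[C@H](C[Zn]Br)CC1(C)C | intermediate
28 | lithium phenoxide of 25 | CCC[C@@H]1CC(=O)Oc2c(I)c(O[Li])c3c(OC(C)(C)CC3=O)c21 | intermediate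
29 | (10R)-6-{[(1S,2R)-3,3-dimethyl-2-(prop-1-en-2-yl)cyclobutyl]methyl}-5-hydroxy-2,2-dimethyl-10-propyl-2,3,9,10-tetrahydro-4H,8H-pyrano[2,3-f]chromene-4,8-dione | C=C(C)[C@H]1[C@H](Cc2c(O)c3c(OC(C)(C)CC3=O)c4c2OC(=O)C[C@H]4CCC)CC1(C)C | intermediate
30 | 3-methylbut-2-en-1-ol | CC(C)=CCO | starting material
31 | di-tert-butyl dicarbonate | CC(C)(C)OC(=O)OC(=O)OC(C)(C)C | starting material
32 | tert-butyl 3-methylbut-2-en-1-yl carbonate | CC(C)=CCOC(=O)OC(C)(C)C | intermediate
33 | (6S,10R)-6-{[(1S,2R)-3,3-dimethyl-2-(prop-1-en-2-yl)cyclobutyl]methyl}-2,2-dimethyl-6-(3-methylbut-2-en-1-yl)-10-propyl-2,3,9,10-tetrahydro-4H,8H-pyrano[2,3-f]chromene-4,5,8(6H)-trione | C=C(C)[C@H]1[C@H](C[C@@]2(CC=C(C)C)C(=O)C3=C(OC(C)(C)CC3=O)C4=C2OC(=O)C[C@H]4CCC)CC1(C)C | intermediate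
34 | (3R)-3-[(6R)-6-{[(1S,2R)-3,3-dimethyl-2-(prop-1-en-2-yl)cyclobutyl]methyl}-5-hydroxy-2,2-dimethyl-6-(3-methylbut-2-en-1-yl)-4,7-dioxo-3,4,6,7-tetrahydro-2H-chromen-8-yl]hexanoic acid | C=C(C)[C@H]1[C@H](C[C@]2(CC=C(C)C)C(=O)C([C@H](CCC)CC(=O)O)=C3OC(C)(C)CC(=O)C3=C2O)CC1(C)C | target

Total step count: 16
Longest linear sequence: 10 (steps 1–7, 13, 15, 16)

Steps most likely to fail

Step 15.
- What may go wrong: too little facial discrimination at C6, O-prenylation that does not revert, attack at the substituted allyl terminus, or re-ionisation of the newly formed C–C bond with erosion of selectivity.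
- Fallback: it sets out from 29 and returns at 34, using the long-known alkylative dearomatisation of C-alkylated acylphloroglucinols with prenyl bromide in aqueous base.
- Excess aqueous KOH at 0–25 °C opens the lactone to the ring-opened hydroxy acid F1 (present as its tripotassium salt). Its C6 lies between two phenoxide oxygens and is the most nucleophilic carbon.
- Prenyl bromide is then added at 0 °C. Acidification should give 34 together with its C6 epimer F2.
- The two are diastereomers, thanks to the three fixed stereocentres, and are separated by preparative reversed-phase HPLC. Catalyst control is thus traded for a separation, and compound 33 is bypassed.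

Step 5.
- What may go wrong: carbometalation at the crowded β-carbon too slow to beat protodeboronation of the boronate, or weak face selection by the diene.
- Fallback: it sets out from 9 and returns at 13, using only known chemistry (copper-mediated conjugate addition, then resolution through covalent diastereomers).
- Isopropenylmagnesium bromide with CuBr·SMe2 and Me3SiCl in THF at −78 °C, followed by NaOMe/MeOH equilibration, should give the racemic trans ester F3.
- LiOH gives the racemic trans acid F4.
- Pivaloyl chloride/Et3N converts F4 into the mixed pivalic anhydride F5.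
- (S)-4-Benzyloxazolidin-2-one with LiCl turns F5 into the (1R,2R)-imide F6 and the (1S,2S)-imide F7, which are separable on silica gel.
- LiBH4 in wet Et2O cleaves F6 reductively to alcohol 13 and returns the auxiliary.

Step 13.
- What may go wrong: opening of the four-membered ring in the cyclobutylmethyl-metal species (β-carbon elimination towards an allyl-stabilised carbanion), or sluggish oxidative addition and transmetalation at the doubly flanked iodide ending in reduction.
- Fallback: it sets out from 13 and 24 and returns at 29. It avoids any cyclobutylmethyl organometallic by making the arene the nucleophile.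
- TEMPO/PhI(OAc)2 oxidises 13 to the aldehyde F8.
- F8 is condensed with 24 at its only free ring carbon under L-proline catalysis to the ortho-quinone methide F9.
- F9 is reduced in the same flask by diethyl 2,6-dimethyl-1,4-dihydropyridine-3,5-dicarboxylate (Knoevenagel-type condensation with conjugate hydride transfer).
- Any epimerisation of F8 at C1' through its enamine only drains towards the more stable trans isomer, since C2' stays fixed.

Further compounds
F1 | step 15 | (3R)-3-(6-{[(1S,2R)-3,3-dimethyl-2-(prop-1-en-2-yl)cyclobutyl]methyl}-5,7-dihydroxy-2,2-dimethyl-4-oxochroman-8-yl)hexanoic acid | C=C(C)[C@H]1[C@H](Cc2c(O)c([C@H](CCC)CC(=O)O)c3OC(C)(C)CC(=O)c3c2O)CC1(C)C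
F2 | step 15 | (6S) epimer of 34 | C=C(C)[C@H]1[C@H](C[C@@]2(CC=C(C)C)C(=O)C([C@H](CCC)CC(=O)O)=C3OC(C)(C)CC(=O)C3=C2O)CC1(C)C
F3 | step 5 | racemic methyl trans-3,3-dimethyl-2-(prop-1-en-2-yl)cyclobutane-1-carboxylate (both enantiomers written) | C=C(C)[C@H]1[C@H](C(=O)OC)CC1(C)C.C=C(C)[C@@H]1[C@@H](C(=O)OC)CC1(C)C
F4 | step 5 | racemic trans-3,3-dimethyl-2-(prop-1-en-2-yl)cyclobutane-1-carboxylic acid (both enantiomers written) | C=C(C)[C@H]1[C@H](C(=O)O)CC1(C)C.C=C(C)[C@@H]1[C@@H](C(=O)O)CC1(C)C
F5 | step 5 | racemic mixed anhydride of F4 with pivalic acid (both enantiomers written) | C=C(C)[C@H]1[C@H](C(=O)OC(=O)C(C)(C)C)CC1(C)C.C=C(C)[C@@H]1[C@@H](C(=O)OC(=O)C(C)(C)C)CC1(C)C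
F6 | step 5 | (4S)-4-benzyl-3-{[(1R,2R)-3,3-dimethyl-2-(prop-1-en-2-yl)cyclobutyl]carbonyl}oxazolidin-2-one | C=C(C)[C@H]1[C@H](C(=O)N2[C@@H](Cc3ccccc3)COC2=O)CC1(C)C
F7 | step 5 | (4S)-4-benzyl-3-{[(1S,2S)-3,3-dimethyl-2-(prop-1-en-2-yl)cyclobutyl]carbonyl}oxazolidin-2-one | C=C(C)[C@@H]1[C@@H](C(=O)N2[C@@H](Cc3ccccc3)COC2=O)CC1(C)C
F8 | step 13 | (1R,2R)-3,3-dimethyl-2-(prop-1-en-2-yl)cyclobutane-1-carbaldehyde | C=C(C)[C@H]1[C@H](C=O)CC1(C)C
F9 | step 13 | ortho-quinone methide from 24 and F8 (exocyclic C6=CH, geometry open) | C=C(C)[C@H]1[C@H](C=C2C(=O)C3=C(OC(C)(C)CC3=O)C4=C2OC(=O)C[C@H]4CCC)CC1(C)C
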